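**Retrosynthetic overview**
1. Target 17 ⇐ reductive radical closure of the cyclopentane (C1–C8a bond) from epoxy-dione 16; C2 comes from a Shi epoxidation of prenyl-dione 15.
2. 15 ⇐ key 1,2-acyl shift of spiro-epoxy ketone 14: cyclohexanone → cycloheptane-1,3-dione (ring expansion).
3. 14 ⇐ B-alkyl Suzuki coupling (butenolide) on vinyl epoxy ketone 11 ⇐ Darzens condensation of chloro ketone 6 with aldehyde 8.
4. 6 ⇐ ketone 4 ⇐ one-pot asymmetric conjugate methylation / α-vinylation of 2-methylcyclohexenone 1 (sets C5 and C6 of the target).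
5. Ring order: six-membered ring (from 1) → seven-membered ring by ring expansion → five-membered ring last.

Assumption: the natural C3a configuration (ring-fusion OH syn to the C4 ketone, internally hydrogen-bonded) is the thermodynamically favoured epimer of the enolisable ring-fusion CH.

**Step 1**
Reactants: 1 2-methylcyclohex-2-en-1-one; 2 bromoethene
Product: 4 (2S,3R)-2-ethenyl-2,3-dimethylcyclohexan-1-one, via bromomagnesium enolate 3 (not isolated)
Conditions: MeMgBr, Cu(OTf)2 (3 mol %), chiral NHC ligand (4 mol %, enantiomer giving 3R), Et2O, −30 °C; then 2, Pd2(dba)3 (2.5 mol %), Q-Phos (5 mol %), THF, −30 → 25 °C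
Reagents that add atoms: methylmagnesium bromide C[Mg]Br
Why: Proposed new method: Cu–NHC-catalysed asymmetric conjugate methylation sets C3 (R) and leaves the regiodefined, fully substituted Mg enolate 3, which is vinylated in the same flask by Pd(0)/Q-Phos (oxidative addition of vinyl bromide, transmetalation to the C-bound Pd enolate on the face anti to the C3 methyl, C–C reductive elimination), giving the quaternary C2 with vinyl trans to C3–Me; the closest known reaction types are Pd-catalysed α-vinylation of preformed Li/Na ketone enolates and conjugate addition–enolate alkylation tandems, but Pd-vinylation of a conjugate-addition-derived Mg enolate has not been shown.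

**Step 2**
Reactants: 4 (2S,3R)-2-ethenyl-2,3-dimethylcyclohexan-1-one
Product: 6 (2S,3R)-6-chloro-2-ethenyl-2,3-dimethylcyclohexan-1-one, via lithium enolate 5 (not isolated)
Conditions: LDA, THF, −78 °C; then TsCl, −78 → 0 °C
Reagents that add atoms: 4-methylbenzenesulfonyl chloride Cc1ccc(cc1)S(Cl)(=O)=O
Why: C6 is the only enolisable position (C2 is quaternary) and the lithium enolate is chlorinated by TsCl as a Cl+ donor (enolate α-halogenation); C6 is left as an epimer mixture because it is erased in steps 4 and 6.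

**Step 3**
Reactants: 7 4-methylpent-3-en-1-ol
Product: 8 4-methylpent-3-enal
Conditions: TEMPO (10 mol %), PhI(OAc)2, CH2Cl2, 0 → 20 °C; used crude
Reagents that add atoms: none
Why: The TEMPO/PhI(OAc)2 (oxoammonium) oxidation stops at the aldehyde under near-neutral conditions, so the β,γ-alkene does not move into conjugation.

**Step 4**
Reactants: 6 (2S,3R)-6-chloro-2-ethenyl-2,3-dimethylcyclohexan-1-one; 8 4-methylpent-3-enal
Product: 11 (5S,6R)-5-ethenyl-5,6-dimethyl-2-(3-methylbut-2-en-1-yl)-1-oxaspiro[2.5]octan-4-one, via lithium chloroenolate 9 (not isolated), via lithium chlorohydrin alkoxide 10 (not isolated)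
Conditions: LiHMDS, THF, −78 °C; then 8, −78 → 20 °C
Reagents that add atoms: none
Why: Darzens condensation: the α-chloro enolate adds to the aldehyde and the alkoxide closes by 3-exo-tet displacement of chloride α to the carbonyl; the two epoxide centres form as a mixture that converges in step 6 (one becomes C=O, the other an enolisable CH).

**Step 5**
Reactants: 11 (5S,6R)-5-ethenyl-5,6-dimethyl-2-(3-methylbut-2-en-1-yl)-1-oxaspiro[2.5]octan-4-one; 12 4-bromofuran-2(5H)-one
Product: 14 4-{2-[(5S,6R)-5,6-dimethyl-2-(3-methylbut-2-en-1-yl)-4-oxo-1-oxaspiro[2.5]octan-5-yl]ethyl}furan-2(5H)-one, via alkyl-9-BBN borane 13 (not isolated)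
Conditions: 9-BBN, THF, 0 → 20 °C; then 12, Pd(dppf)Cl2 (5 mol %), AsPh3 (5 mol %), aq K3PO4, DMF, 20 °C
Reagents that add atoms: none
Why: 9-BBN hydroborates the monosubstituted vinyl group anti-Markovnikov much faster than the trisubstituted alkene or the hindered ketone, and B-alkyl Suzuki–Miyaura coupling with the β-bromobutenolide installs the complete side chain without touching a stereocentre.

**Step 6**
Reactants: 14 4-{2-[(5S,6R)-5,6-dimethyl-2-(3-methylbut-2-en-1-yl)-4-oxo-1-oxaspiro[2.5]octan-5-yl]ethyl}furan-2(5H)-one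
Product: 15 4-{2-[(1S,7R)-1,7-dimethyl-3-(3-methylbut-2-en-1-yl)-2,4-dioxocycloheptyl]ethyl}furan-2(5H)-one
Conditions: BF3·OEt2 (30 mol %), CH2Cl2, −40 → 0 °C; aq NaHCO3
Reagents that add atoms: none
Why: Key ring expansion (Lewis-acid epoxy-ketone rearrangement of the House type): BF3 opens the secondary C2–O bond and the ring acyl carbon C4 shifts 1,2 from spiro C3 to C2 while C3 becomes the new carbonyl, turning the cyclohexanone into the 2-substituted cycloheptane-1,3-dione; acyl migrates in preference to alkyl or hydride and the two set stereocentres are not involved.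

**Step 7**
Reactants: 15 4-{2-[(1S,7R)-1,7-dimethyl-3-(3-methylbut-2-en-1-yl)-2,4-dioxocycloheptyl]ethyl}furan-2(5H)-one
Product: 16 4-{2-[(1S,7R)-3-{[(2R)-3,3-dimethyloxiran-2-yl]methyl}-1,7-dimethyl-2,4-dioxocycloheptyl]ethyl}furan-2(5H)-one
Conditions: Shi ketone (D-fructose-derived, 30 mol %), Oxone, NaHCO3 (pH ≈ 8), Bu4NHSO4 (cat.), MeCN/DMM/H2O, 0 °C
Reagents that add atoms: Oxone (potassium peroxymonosulfate) [K+].[O-]S(=O)(=O)OO
Why: Shi asymmetric epoxidation: the chiral dioxirane attacks only the electron-rich trisubstituted alkene (the butenolide is electron-poor, the seven-ring 1,3-dione is mainly in the diketo form) and sets by reagent control the (R) CH–O centre that becomes C2 of the target.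

**Step 8**
Reactants: 16 4-{2-[(1S,7R)-3-{[(2R)-3,3-dimethyloxiran-2-yl]methyl}-1,7-dimethyl-2,4-dioxocycloheptyl]ethyl}furan-2(5H)-one
Product: 17 (2R,3aS,5S,6R,8aS)-2,8a-dihydroxy-1,1,5,6-tetramethyl-5-[2-(5-oxo-2,5-dihydrofuran-3-yl)ethyl]octahydroazulen-4(1H)-one
Conditions: Cp2TiCl2 (20 mol %), Zn dust, 2,4,6-collidine·HCl, THF (0.01 M, slow addition), 20 °C
Reagents that add atoms: none
Why: Reductive radical epoxide–carbonyl cyclisation (Nugent–RajanBabu titanocene(III) epoxide opening): homolysis of the tertiary C–O bond keeps the (R) C–O centre and gives the tertiary radical, which adds 5-exo to the less hindered ring carbonyl (the other is flanked by the quaternary carbon) while the titanium alkoxide chelates that carbonyl, so the new tertiary alcohol forms cis to the existing oxygen (8aS), and the still enolisable C3a settles as the hydrogen-bonded OH/C=O-syn epimer (3aS).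

**Compound list**
1 | 2-methylcyclohex-2-en-1-one | CC1=CCCCC1=O | starting material
2 | bromoethene (vinyl bromide) | C=CBr | starting material
3 | bromomagnesium (3R)-2,3-dimethylcyclohex-1-en-1-olate | C[C@@H]1CCCC(O[Mg]Br)=C1C | intermediate
4 | (2S,3R)-2-ethenyl-2,3-dimethylcyclohexan-1-one | C[C@@H]1CCCC(=O)[C@@]1(C)C=C | intermediate
5 | lithium (5R,6S)-6-ethenyl-5,6-dimethylcyclohex-1-en-1-olate | C[C@@H]1CCC=C(O[Li])[C@@]1(C)C=C | intermediate
6 | (2S,3R)-6-chloro-2-ethenyl-2,3-dimethylcyclohexan-1-one (C6 epimers) | C[C@@H]1CCC(Cl)C(=O)[C@@]1(C)C=C | intermediate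
7 | 4-methylpent-3-en-1-ol | CC(C)=CCCO | starting material
8 | 4-methylpent-3-enal | CC(C)=CCC=O | intermediate
9 | lithium (5R,6S)-2-chloro-6-ethenyl-5,6-dimethylcyclohex-1-en-1-olate | C[C@@H]1CCC(Cl)=C(O[Li])[C@@]1(C)C=C | intermediate
10 | lithium 1-[(3S,4R)-1-chloro-3-ethenyl-3,4-dimethyl-2-oxocyclohexyl]-4-methylpent-3-en-1-olate | C[C@@H]1CCC(Cl)(C(O[Li])CC=C(C)C)C(=O)[C@@]1(C)C=C | intermediate
11 | (5S,6R)-5-ethenyl-5,6-dimethyl-2-(3-methylbut-2-en-1-yl)-1-oxaspiro[2.5]octan-4-one (epoxide diastereomers) | C[C@@H]1CCC2(OC2CC=C(C)C)C(=O)[C@@]1(C)C=C | intermediate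
12 | 4-bromofuran-2(5H)-one | O=C1OCC(Br)=C1 | starting material
13 | 9-{2-[(5S,6R)-5,6-dimethyl-2-(3-methylbut-2-en-1-yl)-4-oxo-1-oxaspiro[2.5]octan-5-yl]ethyl}-9-borabicyclo[3.3.1]nonane | C[C@@H]1CCC2(OC2CC=C(C)C)C(=O)[C@@]1(C)CCB1C2CCCC1CCC2 | intermediate
14 | 4-{2-[(5S,6R)-5,6-dimethyl-2-(3-methylbut-2-en-1-yl)-4-oxo-1-oxaspiro[2.5]octan-5-yl]ethyl}furan-2(5H)-one | C[C@@H]1CCC2(OC2CC=C(C)C)C(=O)[C@@]1(C)CCC1=CC(=O)OC1 | intermediate
15 | 4-{2-[(1S,7R)-1,7-dimethyl-3-(3-methylbut-2-en-1-yl)-2,4-dioxocycloheptyl]ethyl}furan-2(5H)-one (C3 epimers interconvert) | C[C@@H]1CCC(=O)C(CC=C(C)C)C(=O)[C@@]1(C)CCC1=CC(=O)OC1 | intermediate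
16 | 4-{2-[(1S,7R)-3-{[(2R)-3,3-dimethyloxiran-2-yl]methyl}-1,7-dimethyl-2,4-dioxocycloheptyl]ethyl}furan-2(5H)-one | C[C@@H]1CCC(=O)C(C[C@@H]2C(C)(C)O2)C(=O)[C@@]1(C)CCC1=CC(=O)OC1 | intermediate
17 | (2R,3aS,5S,6R,8aS)-2,8a-dihydroxy-1,1,5,6-tetramethyl-5-[2-(5-oxo-2,5-dihydrofuran-3-yl)ethyl]octahydroazulen-4(1H)-one | C[C@@H]1CC[C@]2(O)[C@H](C[C@@H](O)C2(C)C)C(=O)[C@@]1(C)CCC1=CC(=O)OC1 | target

**Step count**
Total steps: 8. Longest linear sequence: 7 (steps 1, 2, 4, 5, 6, 7, 8).

**Three steps most likely to fail**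

Step 1 (the proposed new one-pot methylation/vinylation). The hindered Mg enolate may not transmetalate to Pd, or may couple with poor diastereoselectivity. The fallback uses known chemistry, sets out from 1 and comes back at 4. The same Cu-catalysed conjugate methylation is run and enolate 3 is trapped with acetaldehyde (conjugate addition–aldol sequence, electrophile again anti to the C3 methyl) to give (2R,3R)-2-(1-hydroxyethyl)-2,3-dimethylcyclohexan-1-one F1 as a carbinol epimer mixture. Burgess dehydration (syn-elimination; only the CH3 β-hydrogens are available) then gives 4.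

Step 6 (the acyl-shift ring expansion). Fluorohydrin formation, alkyl shift, participation of the prenyl alkene, or sequestration of BF3 by the dione could lower the yield. The fallback uses a different, known one-carbon ring expansion (Ito–Saegusa), sets out from 4 and comes back at 15. LDA/TMSCl gives the silyl enol ether {[(5R,6S)-6-ethenyl-5,6-dimethylcyclohex-1-en-1-yl]oxy}trimethylsilane F2. Et2Zn/CH2I2 cyclopropanates the electron-rich enol ether selectively to the siloxycyclopropane {[(2S,3R)-2-ethenyl-2,3-dimethylbicyclo[4.1.0]heptan-1-yl]oxy}trimethylsilane F3. FeCl3 in DMF opens it with ring expansion to (2S,3R)-6-chloro-2-ethenyl-2,3-dimethylcycloheptan-1-one F4, and NaOAc/MeOH eliminates HCl to (6R,7S)-7-ethenyl-6,7-dimethylcyclohept-2-en-1-one F5. Weitz–Scheffer epoxidation (H2O2, NaOH) gives (3S,4R)-3-ethenyl-3,4-dimethyl-8-oxabicyclo[5.1.0]octan-2-one F6. Hydroboration with 9-BBN gives 9-{2-[(3S,4R)-3,4-dimethyl-2-oxo-8-oxabicyclo[5.1.0]octan-3-yl]ethyl}-9-borabicyclo[3.3.1]nonane F7, and Suzuki coupling with 12 as in step 5 gives 4-{2-[(3S,4R)-3,4-dimethyl-2-oxo-8-oxabicyclo[5.1.0]octan-3-yl]ethyl}furan-2(5H)-one F8. Pd(PPh3)4/dppe isomerises the epoxy ketone to the 1,3-dione 4-{2-[(1S,7R)-1,7-dimethyl-2,4-dioxocycloheptyl]ethyl}furan-2(5H)-one F9. Tsuji–Trost C-prenylation (Pd(PPh3)4, Et3B, 3-methylbut-2-en-1-ol) then gives 15.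

Step 8 (radical closure of the cyclopentane). Possible failures are attack at the wrong carbonyl, O-alkylation of the dione enol by the epoxide, loss of the radical to the allylic alcohol, or the wrong C8a/C3a relationship. The fallback sets out from 16 and comes back at 17. The epoxide is isomerised (Al(Oi-Pr)3, toluene, 110 °C) to the allylic alcohol 4-{2-[(1S,7R)-3-[(2R)-2-hydroxy-3-methylbut-3-en-1-yl]-1,7-dimethyl-2,4-dioxocycloheptyl]ethyl}furan-2(5H)-one F10, which is also the expected by-product of a failed step 8. The ring is then closed by a known iron-hydride HAT-initiated ketone–olefin radical cyclisation (Fe(acac)3, PhSiH3, EtOH, 60 °C, high dilution). Hydrogen-atom transfer to the 1,1-disubstituted alkene creates the same tertiary radical without titanium and forms the second methyl group. The free secondary hydroxyl can hydrogen-bond the acceptor carbonyl, and the product is 17.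

**Further compounds**
F1 | step 1 | (2R,3R)-2-(1-hydroxyethyl)-2,3-dimethylcyclohexan-1-one | C[C@@H]1CCCC(=O)[C@@]1(C)C(C)O
F2 | step 6 | {[(5R,6S)-6-ethenyl-5,6-dimethylcyclohex-1-en-1-yl]oxy}trimethylsilane | C[C@@H]1CCC=C(O[Si](C)(C)C)[C@@]1(C)C=C
F3 | step 6 | {[(2S,3R)-2-ethenyl-2,3-dimethylbicyclo[4.1.0]heptan-1-yl]oxy}trimethylsilane | C[C@@H]1CCC2CC2(O[Si](C)(C)C)[C@@]1(C)C=C
F4 | step 6 | (2S,3R)-6-chloro-2-ethenyl-2,3-dimethylcycloheptan-1-one | C[C@@H]1CCC(Cl)CC(=O)[C@@]1(C)C=C
F5 | step 6 | (6R,7S)-7-ethenyl-6,7-dimethylcyclohept-2-en-1-one | C[C@@H]1CCC=CC(=O)[C@@]1(C)C=C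
F6 | step 6 | (3S,4R)-3-ethenyl-3,4-dimethyl-8-oxabicyclo[5.1.0]octan-2-one | C[C@@H]1CCC2OC2C(=O)[C@@]1(C)C=C
F7 | step 6 | 9-{2-[(3S,4R)-3,4-dimethyl-2-oxo-8-oxabicyclo[5.1.0]octan-3-yl]ethyl}-9-borabicyclo[3.3.1]nonane | C[C@@H]1CCC2OC2C(=O)[C@@]1(C)CCB1C2CCCC1CCC2
F8 | step 6 | 4-{2-[(3S,4R)-3,4-dimethyl-2-oxo-8-oxabicyclo[5.1.0]octan-3-yl]ethyl}furan-2(5H)-one | C[C@@H]1CCC2OC2C(=O)[C@@]1(C)CCC1=CC(=O)OC1
F9 | step 6 | 4-{2-[(1S,7R)-1,7-dimethyl-2,4-dioxocycloheptyl]ethyl}furan-2(5H)-one | C[C@@H]1CCC(=O)CC(=O)[C@@]1(C)CCC1=CC(=O)OC1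
F10 | step 8 | 4-{2-[(1S,7R)-3-[(2R)-2-hydroxy-3-methylbut-3-en-1-yl]-1,7-dimethyl-2,4-dioxocycloheptyl]ethyl}furan-2(5H)-one | C[C@@H]1CCC(=O)C(C[C@@H](O)C(C)=C)C(=O)[C@@]1(C)CCC1=CC(=O)OC1
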